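## Retrosynthetic overview

1. Target 14 ⇒ lactol 11 + phenol: the C2–aryl bond is made last by Friedel–Crafts arylation of the oxocarbenium ion, trans to the C3 arm.
2. 11 ⇒ lactone diacetate 10 (lactone → lactol with the acetates kept) ⇒ diol lactone 9.
3. 9 ⇒ hydroxy lactone 7 + CH2O (C3–CH2O bond, trans to C4) ⇒ keto lactone 6 (carbinol centre by asymmetric transfer hydrogenation).
4. 6 ⇒ 3-(4-methoxybenzoyl)cyclobutanone 4 by enantioselective Baeyer–Villiger ring expansion; this forms the only new ring (the oxolane) and sets C4.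
5. 4 ⇒ anisole + 3-oxocyclobutane-1-carboxylic acid (Friedel–Crafts acylation); both benzene rings are bought.

Assumption: formaldehyde, H2O2 and Ac2O are treated as reagents; in step 2 the route is written for the enantiomer of the acid that is found to give (R)-6.

Oxolane locants used below: O1, C2 (aryl), C3 (CH2OAc), C4 (carbinol arm), C5.

## Route

Step 1
Reactants: 1 3-oxocyclobutane-1-carboxylic acid; 2 anisole
Product: 4 3-(4-methoxybenzoyl)cyclobutan-1-one, via 3-oxocyclobutane-1-carbonyl chloride 3 (not isolated)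
Conditions: (COCl)2, cat. DMF, CH2Cl2, 0 °C → rt, concentrate; then 2, AlCl3 (2.2 equiv), CH2Cl2, 0 °C; ice/HCl
Reagents that add atoms: none
Why: Friedel–Crafts acylation of anisole by the acylium ion from 3 is para-selective (OMe director, bulky secondary acyl group), and the cyclobutanone survives as its AlCl3 complex because it neither enolises readily nor acts as an arene electrophile at 0 °C.

Step 2
Reactants: 4 3-(4-methoxybenzoyl)cyclobutan-1-one
Product: 6 (4R)-4-(4-methoxybenzoyl)oxolan-2-one, via Criegee perhydrate adduct 5 (not isolated)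
Conditions: 3,3′-di(pyren-1-yl)-H8-BINOL phosphoric acid (10 mol%) of the enantiomeric series that gives (R)-6, 30% aq. H2O2 (1.5 equiv), CHCl3, −40 °C; Na2S2O3 wash, cold short silica plug, used at once
Reagents that add atoms: hydrogen peroxide, OO
Why: Proposed new method: enantiotopos-selective Baeyer–Villiger ring expansion of a 3-aroylcyclobutanone under chiral phosphoric acid/H2O2 catalysis, in which the acid adds H2O2 only to the strained ketone (the conjugated aryl ketone is not attacked), one of the two enantiotopic ring CH2 groups of the ion-paired Criegee adduct 5 migrates to oxygen (1,2-C→O shift with strain release) inside the chiral pocket while the aroyl C=O gives a second hydrogen-bond contact, so that (R)-6 forms with the ring C–O bond and the C4 centre set; the closest known reaction type is the chiral Brønsted acid (or Sc(III)/N,N′-dioxide) desymmetrising Baeyer–Villiger oxidation of 3-aryl- and 3-alkylcyclobutanones, not shown for 3-acyl substrates whose new stereocentre is α to a ketone.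

Step 3
Reactants: 6 (4R)-4-(4-methoxybenzoyl)oxolan-2-one
Product: 7 (4R)-4-[(S)-hydroxy(4-methoxyphenyl)methyl]oxolan-2-one
Conditions: RuCl[(S,S)-TsDPEN](mesitylene) (2 mol%), HCO2H/Et3N (5:2), CH2Cl2, 30 °C; chromatography
Reagents that add atoms: none
Why: Noyori–Ikariya asymmetric transfer hydrogenation reduces only the aryl ketone, the (S,S)-catalyst delivering hydride to the face that gives the (S)-carbinol (aryl CH/π control, as for acetophenone → (S)-alcohol), while the acidic medium avoids enolisation at C4 and the small amount of (4S) diastereomer from residual ent-6 is removed, which raises the ee.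

Step 4
Reactants: 7 (4R)-4-[(S)-hydroxy(4-methoxyphenyl)methyl]oxolan-2-one
Product: 9 (3S,4R)-3-(hydroxymethyl)-4-[(S)-hydroxy(4-methoxyphenyl)methyl]oxolan-2-one, via dilithium alkoxide enolate 8 (not isolated)
Conditions: LDA (2.3 equiv), THF, −78 °C (7 added to the base); CH2O gas (from cracked paraformaldehyde), −78 °C; AcOH, −78 °C
Reagents that add atoms: formaldehyde, C=O
Why: Aldol addition of the lactone lithium enolate (alkoxide–enolate dianion) to monomeric formaldehyde takes place on the ring face anti to the C4 substituent, as in alkylations of β-substituted butyrolactones, so the new C3 centre is set trans (3S).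

Step 5
Reactants: 9 (3S,4R)-3-(hydroxymethyl)-4-[(S)-hydroxy(4-methoxyphenyl)methyl]oxolan-2-one
Product: 10 [(3S,4R)-4-[(S)-acetoxy(4-methoxyphenyl)methyl]-2-oxooxolan-3-yl]methyl acetate
Conditions: Ac2O (3 equiv), pyridine, DMAP (5 mol%), CH2Cl2, 0 °C → rt
Reagents that add atoms: acetic anhydride, CC(=O)OC(C)=O
Why: DMAP-catalysed acetylation installs both acetates of the target at once under conditions too weakly basic for E1cB loss of the β-acetoxy group or epimerisation at C3.

Step 6
Reactants: 10 [(3S,4R)-4-[(S)-acetoxy(4-methoxyphenyl)methyl]-2-oxooxolan-3-yl]methyl acetate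
Product: 11 [(3S,4R)-4-[(S)-acetoxy(4-methoxyphenyl)methyl]-2-hydroxyoxolan-3-yl]methyl acetate (anomer mixture)
Conditions: Sia2BH (2.5 equiv, from BH3·THF + 2-methylbut-2-ene, 0 °C), THF, 0 °C → rt; then H2O, 0 °C; neutral work-up, used crude
Reagents that add atoms: none
Why: Disiamylborane reduces γ-lactones to lactols but leaves acyclic esters untouched (the classical reduction of O-acylated aldonolactones to acylated furanoses), so both acetates are expected to survive and no stereocentre is touched.

Step 7
Reactants: 11 [(3S,4R)-4-[(S)-acetoxy(4-methoxyphenyl)methyl]-2-hydroxyoxolan-3-yl]methyl acetate; 12 phenol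
Product: 14 [(2R,3S,4R)-4-[(S)-acetoxy(4-methoxyphenyl)methyl]-2-(4-hydroxyphenyl)oxolan-3-yl]methyl acetate, via cyclic oxocarbenium ion 13 (not isolated)
Conditions: 12 (5 equiv), BF3·OEt2 (1.2 equiv), 4 Å MS, CH2Cl2, −78 → −40 °C; sat. NaHCO3
Reagents that add atoms: none
Why: Friedel–Crafts (C-glycosylation-type) arylation in which the hemiacetal ionises at −78 °C well before the benzylic acetate can, phenol attacks 13 through its para carbon (any O-aryl acetal re-ionises) on the face anti to the C3 acetoxymethyl arm, helped by acetate participation, so C2 is set trans (2R), and the benzylic ether can equilibrate to the all-trans isomer.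

## Compound list

1 | 3-oxocyclobutane-1-carboxylic acid | O=C1CC(C1)C(=O)O | starting material
2 | anisole (methoxybenzene) | COc1ccccc1 | starting material
3 | 3-oxocyclobutane-1-carbonyl chloride | O=C1CC(C1)C(=O)Cl | intermediate (not isolated)
4 | 3-(4-methoxybenzoyl)cyclobutan-1-one | COc1ccc(cc1)C(=O)C1CC(=O)C1 | intermediate
5 | (3-hydroperoxy-3-hydroxycyclobutyl)(4-methoxyphenyl)methanone (Criegee perhydrate adduct) | COc1ccc(cc1)C(=O)C1CC(O)(OO)C1 | intermediate (not isolated)
6 | (4R)-4-(4-methoxybenzoyl)oxolan-2-one | COc1ccc(C(=O)[C@H]2COC(=O)C2)cc1 | intermediate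
7 | (4R)-4-[(S)-hydroxy(4-methoxyphenyl)methyl]oxolan-2-one | COc1ccc([C@@H](O)[C@H]2COC(=O)C2)cc1 | intermediate
8 | dilithium alkoxide enolate of 7 | [Li+].[Li+].COc1ccc([C@@H]([O-])[C@H]2COC([O-])=C2)cc1 | intermediate (not isolated)
9 | (3S,4R)-3-(hydroxymethyl)-4-[(S)-hydroxy(4-methoxyphenyl)methyl]oxolan-2-one | COc1ccc([C@@H](O)[C@H]2COC(=O)[C@@H]2CO)cc1 | intermediate
10 | [(3S,4R)-4-[(S)-acetoxy(4-methoxyphenyl)methyl]-2-oxooxolan-3-yl]methyl acetate | COc1ccc([C@@H](OC(C)=O)[C@H]2COC(=O)[C@@H]2COC(C)=O)cc1 | intermediate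
11 | [(3S,4R)-4-[(S)-acetoxy(4-methoxyphenyl)methyl]-2-hydroxyoxolan-3-yl]methyl acetate (C2 epimers) | COc1ccc([C@@H](OC(C)=O)[C@H]2COC(O)[C@@H]2COC(C)=O)cc1 | intermediate
12 | phenol | Oc1ccccc1 | starting material
13 | (3S,4R)-3-(acetoxymethyl)-4-[(S)-acetoxy(4-methoxyphenyl)methyl]-3,4-dihydro-2H-furan-1-ium (cyclic oxocarbenium ion) | COc1ccc([C@@H](OC(C)=O)[C@H]2C[O+]=C[C@@H]2COC(C)=O)cc1 | intermediate (not isolated)
14 | [(2R,3S,4R)-4-[(S)-acetoxy(4-methoxyphenyl)methyl]-2-(4-hydroxyphenyl)oxolan-3-yl]methyl acetate | COc1ccc([C@@H](OC(C)=O)[C@H]2CO[C@@H](c3ccc(O)cc3)[C@@H]2COC(C)=O)cc1 | target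

## Step count and risks

Total steps: 7. Longest linear sequence: 7 (1 → 4 → 6 → 7 → 9 → 10 → 11 → 14).

The three steps most likely to fail:

**Step 2 (the proposed new method).** The ee on a 3-aroyl substrate is unknown, and the new centre in 6 is α to a ketone and can erode. Fallback with known chemistry, setting out from 4: mCPBA (1.05 equiv), NaHCO3, CH2Cl2, 0 °C gives racemic 4-(4-methoxybenzoyl)oxolan-2-one F1 by an ordinary cyclobutanone Baeyer–Villiger oxidation. The transfer hydrogenation of step 3 applied to F1 is reagent-controlled at the carbinol carbon and gives 7 together with its diastereomer (4S)-4-[(S)-hydroxy(4-methoxyphenyl)methyl]oxolan-2-one F2. F2 is removed by chromatography or crystallisation (at most 50% yield), and the route is rejoined at 7.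

**Step 4.** The dianion may translactonise through the benzylic alkoxide, and formaldehyde can over-react or revert. Fallback, setting out from 7: TBSOTf and 2,6-lutidine give (4R)-4-[(S)-(tert-butyldimethylsilyloxy)(4-methoxyphenyl)methyl]oxolan-2-one F3. Its mono-enolate (LDA, 1.1 equiv, −78 °C) is hydroxymethylated with formaldehyde to (3S,4R)-3-(hydroxymethyl)-4-[(S)-(tert-butyldimethylsilyloxy)(4-methoxyphenyl)methyl]oxolan-2-one F4. HF·pyridine in THF at 0 °C removes the silyl group and the route is rejoined at 9.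

**Step 7.** The para-methoxybenzylic acetate may ionise, ortho- or O-arylation may compete, and elimination of 13 to the enol ether is possible. Fallback, setting out from 11, replaces C–H alkylation of phenol by ipso transfer from an aryl metal:
- 11 with PhSO2H and CaCl2 in CH2Cl2 gives the anomeric sulfone [(3S,4R)-4-[(S)-acetoxy(4-methoxyphenyl)methyl]-2-(phenylsulfonyl)oxolan-3-yl]methyl acetate F5.
- Separately, bought 4-bromophenol (8 heavy atoms) is silylated (TBSCl, imidazole) to (4-bromophenoxy)(tert-butyl)dimethylsilane F6. Mg in THF converts it into [4-(tert-butyldimethylsilyloxy)phenyl]magnesium bromide F7, and ZnBr2 into [4-(tert-butyldimethylsilyloxy)phenyl]zinc bromide F8.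
- F8 displaces the sulfone of F5 in THF at rt through the oxocarbenium ion, trans to the C3 arm and without touching the esters, to give [(2R,3S,4R)-4-[(S)-acetoxy(4-methoxyphenyl)methyl]-2-[4-(tert-butyldimethylsilyloxy)phenyl]oxolan-3-yl]methyl acetate F9.
- TBAF/AcOH in THF at 0 °C then frees the phenol and the route comes back at 14.

## Further compounds

F1 | step 2 | racemic 4-(4-methoxybenzoyl)oxolan-2-one | COc1ccc(C(=O)C2COC(=O)C2)cc1
F2 | step 2 | (4S)-4-[(S)-hydroxy(4-methoxyphenyl)methyl]oxolan-2-one | COc1ccc([C@@H](O)[C@@H]2COC(=O)C2)cc1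
F3 | step 4 | (4R)-4-[(S)-(tert-butyldimethylsilyloxy)(4-methoxyphenyl)methyl]oxolan-2-one | COc1ccc([C@@H](O[Si](C)(C)C(C)(C)C)[C@H]2COC(=O)C2)cc1
F4 | step 4 | (3S,4R)-3-(hydroxymethyl)-4-[(S)-(tert-butyldimethylsilyloxy)(4-methoxyphenyl)methyl]oxolan-2-one | COc1ccc([C@@H](O[Si](C)(C)C(C)(C)C)[C@H]2COC(=O)[C@@H]2CO)cc1
F5 | step 7 | [(3S,4R)-4-[(S)-acetoxy(4-methoxyphenyl)methyl]-2-(phenylsulfonyl)oxolan-3-yl]methyl acetate | COc1ccc([C@@H](OC(C)=O)[C@H]2COC(S(=O)(=O)c3ccccc3)[C@@H]2COC(C)=O)cc1
F6 | step 7 | (4-bromophenoxy)(tert-butyl)dimethylsilane | CC(C)(C)[Si](C)(C)Oc1ccc(Br)cc1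
F7 | step 7 | [4-(tert-butyldimethylsilyloxy)phenyl]magnesium bromide | CC(C)(C)[Si](C)(C)Oc1ccc([Mg]Br)cc1
F8 | step 7 | [4-(tert-butyldimethylsilyloxy)phenyl]zinc bromide | CC(C)(C)[Si](C)(C)Oc1ccc([Zn]Br)cc1
F9 | step 7 | [(2R,3S,4R)-4-[(S)-acetoxy(4-methoxyphenyl)methyl]-2-[4-(tert-butyldimethylsilyloxy)phenyl]oxolan-3-yl]methyl acetate | COc1ccc([C@@H](OC(C)=O)[C@H]2CO[C@@H](c3ccc(O[Si](C)(C)C(C)(C)C)cc3)[C@@H]2COC(C)=O)cc1
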